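## Retrosynthetic overview

1. The target comes from C9‑selective acylation of the 8α,9α‑diol (via its stannylene acetal) with (Z)‑3‑methylpent‑2‑enoyl chloride, made by syn‑carbocupration of ethyl pent‑2‑ynoate; C2–O desilylation is last.
2. The 7β‑isopropenyl/8α‑OH pair comes from trans‑diaxial cuprate opening of a 7α,8α‑epoxy‑9α‑ol, made by hydroxyl‑directed epoxidation of the Δ7‑9α‑ol.
3. The Δ7‑9α‑ol comes from a 9α‑silyloxy‑8‑ketone (enol triflate, then reduction), which comes from Rubottom oxidation of the Δ8 silyl enol ether formed by Li/NH3 reduction of an octalone (this sets the trans ring fusion).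
4. The C2 hydroxyl is the isopropenyl group of carvone, converted by ozonolysis/Criegee rearrangement.
5. The octalone comes from the key intermolecular Mukaiyama–Michael addition of a carvone‑derived silyl enol ether to methyl vinyl ketone (quaternary C5), then aldol condensation; ring A is (S)‑carvone, ring B is formed second.

Convention (one line): eremophilane numbering is used for the decalin (ring A = C1–C5, C10; ring B = C5–C10; C5 carries the angular methyl, C4 the secondary methyl); β is the face of the C5 methyl, α the opposite face.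

## Route

Step 1
Reactants: 1 (S)-(+)-carvone
Product: 3 (3S,5S)-2,3-dimethyl-5-isopropenyl-1-(trimethylsilyloxy)cyclohex-1-ene, via lithium enolate 2 (not isolated)
Conditions: MeLi (2.2 equiv), CuI (1.1 equiv), Et2O, 0 °C; add 1, −20 °C; then TMSCl, Et3N, −20 °C → rt
Reagents that add atoms: lithium dimethylcuprate [Li+].C[Cu-]C (made in the flask from methyllithium C[Li] and CuI); chlorotrimethylsilane C[Si](C)(C)Cl
Why: Conjugate addition of the Gilman cuprate to the enone occurs anti to the isopropenyl group (axial attack on the half‑chair), setting the new methyl‑bearing centre trans to isopropenyl, and O‑silylation traps the regiodefined enolate as its silyl enol ether.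

Step 2
Reactants: 3 (3S,5S)-2,3-dimethyl-5-isopropenyl-1-(trimethylsilyloxy)cyclohex-1-ene; 4 methyl vinyl ketone
Product: 5 (2R,3S,5S)-2,3-dimethyl-2-(3-oxobutyl)-5-isopropenylcyclohexan-1-one
Conditions: BF3·OEt2 (1.0 equiv), i-PrOH (1.0 equiv), CH2Cl2, −78 °C; aq NaHCO3
Reagents that add atoms: none
Why: Lewis‑acid‑mediated Mukaiyama–Michael addition of the tetrasubstituted silyl enol ether to the enone forms the quaternary carbon regiospecifically, the acceptor approaching the face anti to the adjacent pseudoaxial C3 methyl so that the two methyls end up cis.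

Step 3
Reactants: 5 (2R,3S,5S)-2,3-dimethyl-2-(3-oxobutyl)-5-isopropenylcyclohexan-1-one
Product: 7 2α-isopropenyl-4β,5β-dimethyloctal-9(10)-en-8-one, via ketol 6 (not isolated)
Conditions: KOH, MeOH, rt → 60 °C
Reagents that add atoms: none
Why: Base‑mediated intramolecular aldol condensation (the ring‑closing half of a Robinson annulation) of the 1,5‑diketone followed by E1cB dehydration gives the conjugated octalone without touching the existing stereocentres.

Step 4
Reactants: 7 2α-isopropenyl-4β,5β-dimethyloctal-9(10)-en-8-one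
Product: 9 2α-isopropenyl-4β,5β-dimethyl-8-(trimethylsilyloxy)-10αH-octal-8(9)-ene, via lithium enolate 8 (not isolated)
Conditions: Li (2.5 equiv), NH3(l)/THF, t-BuOH (1.0 equiv), −78 °C; isoprene; evaporate NH3; TMSCl, Et3N, THF, 0 °C
Reagents that add atoms: chlorotrimethylsilane C[Si](C)(C)Cl
Why: Dissolving‑metal conjugate reduction protonates the β‑carbon C10 axially to give the trans ring fusion (10α‑H, anti to the angular methyl) and leaves the regiospecific C8–C9 lithium enolate, which TMSCl traps on oxygen (reductive enolate trapping).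

Step 5
Reactants: 9 2α-isopropenyl-4β,5β-dimethyl-8-(trimethylsilyloxy)-10αH-octal-8(9)-ene
Product: 12 9α-hydroxy-2α-isopropenyl-4β,5β-dimethyl-10αH-decalin-8-one, via silyloxy epoxide 10 (not isolated), via silyloxy ketone 11 (not isolated)
Conditions: mCPBA (1.0 equiv), NaHCO3, CH2Cl2, −20 °C; then 1 M HCl, THF, 0 °C
Reagents that add atoms: meta-chloroperbenzoic acid OOC(=O)c1cccc(Cl)c1
Why: In this Rubottom oxidation the electron‑rich silyl enol ether is epoxidised far faster than the isopropenyl group and from the α face opposite the axial angular methyl, and silyl migration then hydrolysis gives the equatorial 9α‑hydroxy ketone, which is also the thermodynamically preferred C9 epimer.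

Step 6
Reactants: 12 9α-hydroxy-2α-isopropenyl-4β,5β-dimethyl-10αH-decalin-8-one
Product: 13 9α-(tert-butyldimethylsilyloxy)-2α-isopropenyl-4β,5β-dimethyl-10αH-decalin-8-one
Conditions: TBSOTf, 2,6-lutidine, CH2Cl2, −78 → 0 °C
Reagents that add atoms: tert-butyldimethylsilyl triflate CC(C)(C)[Si](C)(C)OS(=O)(=O)C(F)(F)F
Why: O‑Silylation of the secondary alcohol with the silyl triflate and a hindered pyridine base is fast at low temperature and blocks the ketol against base‑induced isomerisation in later steps.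

Step 7
Reactants: 13 9α-(tert-butyldimethylsilyloxy)-2α-isopropenyl-4β,5β-dimethyl-10αH-decalin-8-one
Product: 16 2α-acetoxy-9α-(tert-butyldimethylsilyloxy)-4β,5β-dimethyl-10αH-decalin-8-one, via methoxy hydroperoxide 14 (not isolated), via peracetate 15 (not isolated)
Conditions: O3, CH2Cl2/MeOH (4:1), NaHCO3, −78 °C; N2 purge; then Ac2O, Et3N, DMAP (cat.), 0 → 40 °C
Reagents that add atoms: ozone [O-][O+]=O; methanol CO (acetic anhydride acylates the hydroperoxide but none of its atoms stay in 16)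
Why: Ozonolysis of the only alkene in methanol gives the methoxy hydroperoxide, whose peracetate undergoes Criegee rearrangement with migration of the secondary ring carbon C2 to oxygen with retention of configuration, converting isopropenyl into the 2α‑acetate.

Step 8
Reactants: 16 2α-acetoxy-9α-(tert-butyldimethylsilyloxy)-4β,5β-dimethyl-10αH-decalin-8-one
Product: 17 9α-(tert-butyldimethylsilyloxy)-2α-hydroxy-4β,5β-dimethyl-10αH-decalin-8-one
Conditions: K2CO3, MeOH, 0 °C → rt
Reagents that add atoms: none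
Why: Mild base‑catalysed transesterification (methanolysis) removes the acetate while the silyl ether survives, and any enolisation at C9 only returns the favoured equatorial 9α epimer.

Step 9
Reactants: 17 9α-(tert-butyldimethylsilyloxy)-2α-hydroxy-4β,5β-dimethyl-10αH-decalin-8-one
Product: 18 9α-(tert-butyldimethylsilyloxy)-2α-(tert-butyldiphenylsilyloxy)-4β,5β-dimethyl-10αH-decalin-8-one
Conditions: TBDPSCl, imidazole, DMAP (cat.), DMF, 40 °C
Reagents that add atoms: tert-butyldiphenylsilyl chloride CC(C)(C)[Si](Cl)(c1ccccc1)c1ccccc1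
Why: Standard O‑silylation installs a robust tert‑butyldiphenylsilyl ether on the axial C2 alcohol that will outlast the later acid removal of the C9 silyl ether.

Step 10
Reactants: 18 9α-(tert-butyldimethylsilyloxy)-2α-(tert-butyldiphenylsilyloxy)-4β,5β-dimethyl-10αH-decalin-8-one
Product: 20 9α-(tert-butyldimethylsilyloxy)-2α-(tert-butyldiphenylsilyloxy)-4β,5β-dimethyl-10αH-octal-7-en-8-yl triflate, via lithium enolate 19 (not isolated)
Conditions: LiN(SiMe3)2, THF, −78 °C; then Comins' reagent, −78 → 0 °C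
Reagents that add atoms: Comins' reagent, N-(5-chloropyridin-2-yl)bis(trifluoromethanesulfonyl)imide FC(F)(F)S(=O)(=O)N(c1ccc(Cl)cn1)S(=O)(=O)C(F)(F)F
Why: Kinetic deprotonation occurs at the unhindered C7 methylene and not at the oxygen‑bearing C9 methine, and O‑sulfonylation of the enolate gives the C7–C8 enol triflate.

Step 11
Reactants: 20 9α-(tert-butyldimethylsilyloxy)-2α-(tert-butyldiphenylsilyloxy)-4β,5β-dimethyl-10αH-octal-7-en-8-yl triflate
Product: 21 9α-(tert-butyldimethylsilyloxy)-2α-(tert-butyldiphenylsilyloxy)-4β,5β-dimethyl-10αH-octal-7-ene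
Conditions: Pd(OAc)2 (5 mol %), PPh3 (10 mol %), Bu3N, HCO2H, DMF, 60 °C
Reagents that add atoms: none
Why: Palladium‑catalysed formate reduction of the vinyl triflate (oxidative addition to zerovalent palladium, decarboxylation of formate to a palladium hydride, reductive elimination) replaces the triflate by hydrogen and leaves the C7–C8 alkene in place.

Step 12
Reactants: 21 9α-(tert-butyldimethylsilyloxy)-2α-(tert-butyldiphenylsilyloxy)-4β,5β-dimethyl-10αH-octal-7-ene
Product: 22 2α-(tert-butyldiphenylsilyloxy)-4β,5β-dimethyl-10αH-octal-7-en-9α-ol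
Conditions: camphorsulfonic acid (0.2 equiv), MeOH/CH2Cl2 (1:1), 0 °C → rt
Reagents that add atoms: none
Why: Acid‑catalysed methanolysis cleaves the tert‑butyldimethylsilyl ether much faster than the bulkier and more acid‑stable tert‑butyldiphenylsilyl ether, unveiling the allylic 9α‑alcohol.

Step 13
Reactants: 22 2α-(tert-butyldiphenylsilyloxy)-4β,5β-dimethyl-10αH-octal-7-en-9α-ol
Product: 23 7α,8α-epoxy-2α-(tert-butyldiphenylsilyloxy)-4β,5β-dimethyl-10αH-decalin-9α-ol
Conditions: mCPBA, NaHCO3, CH2Cl2, 0 °C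
Reagents that add atoms: meta-chloroperbenzoic acid OOC(=O)c1cccc(Cl)c1
Why: Hydroxyl‑directed (Henbest) epoxidation delivers oxygen syn to the pseudoequatorial 9α‑hydroxyl, which is also the face opposite the axial angular methyl, giving the 7α,8α‑epoxide.

Step 14
Reactants: 23 7α,8α-epoxy-2α-(tert-butyldiphenylsilyloxy)-4β,5β-dimethyl-10αH-decalin-9α-ol
Product: 24 2α-(tert-butyldiphenylsilyloxy)-7β-isopropenyl-4β,5β-dimethyl-10αH-decalin-8α,9α-diol
Conditions: isopropenylmagnesium bromide (5 equiv), CuI (20 mol %), THF, −30 → 0 °C; aq NH4Cl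
Reagents that add atoms: isopropenylmagnesium bromide CC(=C)[Mg]Br
Why: Copper‑catalysed Grignard opening of the epoxide follows the Fürst–Plattner rule in the rigid trans‑decalin, so isopropenyl enters C7 axially from the β face with inversion (trans‑diaxial opening, the course taken by nucleophiles with 2α,3α‑epoxy steroids) and the 8α‑oxygen is retained as the axial alcohol.

Step 15
Reactants: 25 ethyl pent-2-ynoate
Product: 27 ethyl (2Z)-3-methylpent-2-enoate, via vinylcuprate 26 (not isolated)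
Conditions: MeLi (2.2 equiv), CuI (1.1 equiv), THF, 0 °C; add 25, −78 °C; MeOH quench at −78 °C
Reagents that add atoms: lithium dimethylcuprate [Li+].C[Cu-]C (made in the flask from methyllithium C[Li] and CuI)
Why: Syn‑carbocupration (conjugate addition) of the Gilman reagent to the ynoate at low temperature places methyl and copper cis, so protonation of the vinylcopper with retention gives the Z‑enoate with ethyl cis to the ester.

Step 16
Reactants: 27 ethyl (2Z)-3-methylpent-2-enoate
Product: 28 (2Z)-3-methylpent-2-enoic acid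
Conditions: LiOH, THF/MeOH/H2O, rt; then 1 M HCl to pH 2
Reagents that add atoms: lithium hydroxide [Li+].[OH-]
Why: Saponification of the ethyl ester by hydroxide (acyl substitution) does not affect the geometry of the trisubstituted alkene.

Step 17
Reactants: 28 (2Z)-3-methylpent-2-enoic acid
Product: 29 (2Z)-3-methylpent-2-enoyl chloride
Conditions: 1-chloro-N,N,2-trimethylprop-1-en-1-amine (Ghosez reagent), CH2Cl2, 0 °C → rt; concentrate and use at once
Reagents that add atoms: 1-chloro-N,N,2-trimethylprop-1-en-1-amine CC(C)=C(Cl)N(C)C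
Why: The Ghosez reagent converts the acid into its chloride under neutral conditions, avoiding acid‑ or base‑induced Z/E isomerisation or deconjugation.

Step 18
Reactants: 24 2α-(tert-butyldiphenylsilyloxy)-7β-isopropenyl-4β,5β-dimethyl-10αH-decalin-8α,9α-diol; 29 (2Z)-3-methylpent-2-enoyl chloride
Product: 31 2α-(tert-butyldiphenylsilyloxy)-8α-hydroxy-7β-isopropenyl-4β,5β-dimethyl-10αH-decalin-9α-yl (2Z)-3-methylpent-2-enoate, via stannylene acetal 30 (not isolated)
Conditions: Bu2SnO (1.1 equiv), toluene, reflux, Dean–Stark; then 29 (1.1 equiv), toluene, 0 °C → rt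
Reagents that add atoms: none
Why: The cis‑diol forms a five‑membered dibutylstannylene acetal whose equatorial oxygen (O9) is the more nucleophilic, so base‑free acylation with the acid chloride occurs selectively at C9 and not at the axial O8 (regioselective stannylene‑mediated acylation).

Step 19
Reactants: 31 2α-(tert-butyldiphenylsilyloxy)-8α-hydroxy-7β-isopropenyl-4β,5β-dimethyl-10αH-decalin-9α-yl (2Z)-3-methylpent-2-enoate
Product: 32 (2S,4S,5R,7R,8R,9S,10R)-2,8-dihydroxyeremophil-11-en-9-yl (2Z)-3-methylpent-2-enoate (CNP0129603.1)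
Conditions: HF·pyridine, pyridine, THF, 0 °C → rt
Reagents that add atoms: none
Why: Pyridine‑buffered HF·pyridine cleaves the silyl ether by fluoride‑driven desilylation under mildly acidic conditions in which neither acyl migration between O9 and O8 nor alkene isomerisation occurs.

## Compound list

1 | (S)-(+)-carvone, (5S)-2-methyl-5-(prop-1-en-2-yl)cyclohex-2-en-1-one | CC1=CC[C@H](C(C)=C)CC1=O | starting material
2 | lithium (3S,5S)-2,3-dimethyl-5-(prop-1-en-2-yl)cyclohex-1-en-1-olate (3-methyl trans to isopropenyl) | C[C@H]1C[C@H](C(C)=C)CC([O-])=C1C.[Li+] | intermediate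
3 | trimethyl{[(3S,5S)-2,3-dimethyl-5-(prop-1-en-2-yl)cyclohex-1-en-1-yl]oxy}silane | C[C@H]1C[C@H](C(C)=C)CC(O[Si](C)(C)C)=C1C | intermediate
4 | methyl vinyl ketone (but-3-en-2-one) | CC(=O)C=C | starting material
5 | (2R,3S,5S)-2,3-dimethyl-2-(3-oxobutyl)-5-(prop-1-en-2-yl)cyclohexan-1-one (methyls cis, oxobutyl chain trans to the 3-methyl) | CC(=O)CC[C@]1(C)[C@@H](C)C[C@H](C(C)=C)CC1=O | intermediate
6 | ketol, 10β-hydroxy-2α-isopropenyl-4β,5β-dimethyldecalin-8-one (cis-fused aldol adduct) | O=C1CC[C@]2(C)[C@@H](C)C[C@H](C(C)=C)C[C@]2(O)C1 | intermediate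
7 | 2α-isopropenyl-4β,5β-dimethyloctal-9(10)-en-8-one, (4aR,5S,7S)-4a,5-dimethyl-7-(prop-1-en-2-yl)-4,4a,5,6,7,8-hexahydronaphthalen-2(3H)-one | O=C1CC[C@]2(C)[C@@H](C)C[C@H](C(C)=C)CC2=C1 | intermediate
8 | lithium C8–C9 enolate of 2α-isopropenyl-4β,5β-dimethyl-10αH-decalin-8-one (trans-fused) | C1C[C@]2(C)[C@@H](C)C[C@H](C(C)=C)C[C@H]2C=C1[O-].[Li+] | intermediate
9 | 2α-isopropenyl-4β,5β-dimethyl-8-(trimethylsilyloxy)-10αH-octal-8(9)-ene | C1C[C@]2(C)[C@@H](C)C[C@H](C(C)=C)C[C@H]2C=C1O[Si](C)(C)C | intermediate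
10 | 8α,9α-epoxy-2α-isopropenyl-4β,5β-dimethyl-8β-(trimethylsilyloxy)-10αH-decalin | C1C[C@]2(C)[C@@H](C)C[C@H](C(C)=C)C[C@H]2[C@@H]3O[C@@]31O[Si](C)(C)C | intermediate
11 | 2α-isopropenyl-4β,5β-dimethyl-9α-(trimethylsilyloxy)-10αH-decalin-8-one | C1C[C@]2(C)[C@@H](C)C[C@H](C(C)=C)C[C@H]2[C@H](O[Si](C)(C)C)C1=O | intermediate
12 | 9α-hydroxy-2α-isopropenyl-4β,5β-dimethyl-10αH-decalin-8-one | C1C[C@]2(C)[C@@H](C)C[C@H](C(C)=C)C[C@H]2[C@H](O)C1=O | intermediate
13 | 9α-(tert-butyldimethylsilyloxy)-2α-isopropenyl-4β,5β-dimethyl-10αH-decalin-8-one | C1C[C@]2(C)[C@@H](C)C[C@H](C(C)=C)C[C@H]2[C@H](O[Si](C)(C)C(C)(C)C)C1=O | intermediate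
14 | 9α-(tert-butyldimethylsilyloxy)-2α-(1-hydroperoxy-1-methoxyethyl)-4β,5β-dimethyl-10αH-decalin-8-one (both epimers at the peroxy carbon) | C1C[C@]2(C)[C@@H](C)C[C@H](C(C)(OC)OO)C[C@H]2[C@H](O[Si](C)(C)C(C)(C)C)C1=O | intermediate
15 | peracetate of 14, 2α-[1-(acetylperoxy)-1-methoxyethyl] analogue | C1C[C@]2(C)[C@@H](C)C[C@H](C(C)(OC)OOC(C)=O)C[C@H]2[C@H](O[Si](C)(C)C(C)(C)C)C1=O | intermediate
16 | 2α-acetoxy-9α-(tert-butyldimethylsilyloxy)-4β,5β-dimethyl-10αH-decalin-8-one | C1C[C@]2(C)[C@@H](C)C[C@H](OC(C)=O)C[C@H]2[C@H](O[Si](C)(C)C(C)(C)C)C1=O | intermediate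
17 | 9α-(tert-butyldimethylsilyloxy)-2α-hydroxy-4β,5β-dimethyl-10αH-decalin-8-one | C1C[C@]2(C)[C@@H](C)C[C@H](O)C[C@H]2[C@H](O[Si](C)(C)C(C)(C)C)C1=O | intermediate
18 | 9α-(tert-butyldimethylsilyloxy)-2α-(tert-butyldiphenylsilyloxy)-4β,5β-dimethyl-10αH-decalin-8-one | C1C[C@]2(C)[C@@H](C)C[C@H](O[Si](c3ccccc3)(c3ccccc3)C(C)(C)C)C[C@H]2[C@H](O[Si](C)(C)C(C)(C)C)C1=O | intermediate
19 | lithium C7–C8 enolate of 18 | C=1C[C@]2(C)[C@@H](C)C[C@H](O[Si](c3ccccc3)(c3ccccc3)C(C)(C)C)C[C@H]2[C@H](O[Si](C)(C)C(C)(C)C)C=1[O-].[Li+] | intermediate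
20 | 9α-(tert-butyldimethylsilyloxy)-2α-(tert-butyldiphenylsilyloxy)-4β,5β-dimethyl-10αH-octal-7-en-8-yl trifluoromethanesulfonate | C=1C[C@]2(C)[C@@H](C)C[C@H](O[Si](c3ccccc3)(c3ccccc3)C(C)(C)C)C[C@H]2[C@H](O[Si](C)(C)C(C)(C)C)C=1OS(=O)(=O)C(F)(F)F | intermediate
21 | 9α-(tert-butyldimethylsilyloxy)-2α-(tert-butyldiphenylsilyloxy)-4β,5β-dimethyl-10αH-octal-7-ene | C=1C[C@]2(C)[C@@H](C)C[C@H](O[Si](c3ccccc3)(c3ccccc3)C(C)(C)C)C[C@H]2[C@H](O[Si](C)(C)C(C)(C)C)C=1 | intermediate
22 | 2α-(tert-butyldiphenylsilyloxy)-4β,5β-dimethyl-10αH-octal-7-en-9α-ol | C=1C[C@]2(C)[C@@H](C)C[C@H](O[Si](c3ccccc3)(c3ccccc3)C(C)(C)C)C[C@H]2[C@H](O)C=1 | intermediate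
23 | 7α,8α-epoxy-2α-(tert-butyldiphenylsilyloxy)-4β,5β-dimethyl-10αH-decalin-9α-ol | O1[C@@H]2C[C@]3(C)[C@@H](C)C[C@H](O[Si](c4ccccc4)(c4ccccc4)C(C)(C)C)C[C@H]3[C@H](O)[C@H]12 | intermediate
24 | 2α-(tert-butyldiphenylsilyloxy)-7β-isopropenyl-4β,5β-dimethyl-10αH-decalin-8α,9α-diol | C=C(C)[C@H]1C[C@]2(C)[C@@H](C)C[C@H](O[Si](c3ccccc3)(c3ccccc3)C(C)(C)C)C[C@H]2[C@H](O)[C@@H]1O | intermediate
25 | ethyl pent-2-ynoate | CCC#CC(=O)OCC | starting material
26 | lithium methyl[1-(ethoxycarbonyl)-2-methylbut-1-en-1-yl]cuprate (copper cis to the new methyl) | CC/C(C)=C(\C(=O)OCC)[Cu-]C.[Li+] | intermediate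
27 | ethyl (2Z)-3-methylpent-2-enoate | CC/C(C)=C\C(=O)OCC | intermediate
28 | (2Z)-3-methylpent-2-enoic acid | CC/C(C)=C\C(=O)O | intermediate
29 | (2Z)-3-methylpent-2-enoyl chloride | CC/C(C)=C\C(=O)Cl | intermediate
30 | 8α,9α-O-dibutylstannylene acetal of 24 | C=C(C)[C@H]1C[C@]2(C)[C@@H](C)C[C@H](O[Si](c3ccccc3)(c3ccccc3)C(C)(C)C)C[C@H]2[C@@H]4O[Sn](CCCC)(CCCC)O[C@H]14 | intermediate
31 | 2α-(tert-butyldiphenylsilyloxy)-8α-hydroxy-7β-isopropenyl-4β,5β-dimethyl-10αH-decalin-9α-yl (2Z)-3-methylpent-2-enoate | C=C(C)[C@H]1C[C@]2(C)[C@@H](C)C[C@H](O[Si](c3ccccc3)(c3ccccc3)C(C)(C)C)C[C@H]2[C@H](OC(=O)/C=C(/C)CC)[C@@H]1O | intermediate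
32 | (2S,4S,5R,7R,8R,9S,10R)-2,8-dihydroxyeremophil-11-en-9-yl (2Z)-3-methylpent-2-enoate (2α,8α-dihydroxy-9α-acyloxy-10αH) | C=C(C)[C@H]1C[C@]2(C)[C@@H](C)C[C@H](O)C[C@H]2[C@H](OC(=O)/C=C(/C)CC)[C@@H]1O | target

## Totals and risks

Total step count: 19. Longest linear sequence: 16 steps (steps 1–14, 18, 19, from (S)-carvone); the side-chain branch is 3 steps (15–17).

Three steps most likely to fail:

Step 14. The nucleophile must enter C7 axially, syn to the C5 methyl, and a bulky sp2 group may react slowly or lose out to bromohydrin formation by magnesium bromide. The fallback sets out from 23 and comes back at 24, replacing the isopropenyl nucleophile with a slim acetylide and building the methyl branch afterwards. Lithium (trimethylsilyl)acetylide with BF3·OEt2 in THF at −78 °C opens the epoxide in the same trans‑diaxial sense to give 2α-(tert-butyldiphenylsilyloxy)-7β-(trimethylsilylethynyl)-4β,5β-dimethyl-10αH-decalin-8α,9α-diol F4. K2CO3 in MeOH removes the silyl group to give the 7β-ethynyl diol F5. Zirconium‑catalysed methylalumination (Me3Al, Cp2ZrCl2, CH2Cl2, rt) adds methyl to the internal alkyne carbon to give the alkenylalane F6, and protonolysis with water gives the isopropenyl diol 24.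

Step 2. A quaternary centre is made next to a tertiary one with a polymerisable acceptor, so yield and facial selectivity may suffer. The fallback sets out from 3 and comes back at 5, using a neutral imine/enamine Michael addition in place of the Lewis‑acid reaction. Aqueous HCl in THF hydrolyses 3 to (3S,5S)-2,3-dimethyl-5-(prop-1-en-2-yl)cyclohexan-1-one F1 (C2 epimers). Benzylamine in toluene with water removal gives the N-benzyl imine F2. Its more substituted secondary enamine tautomer adds to methyl vinyl ketone in THF at rt, anti to the C3 methyl, to give the N-benzyl imine of the diketone F3. Aqueous acetic acid hydrolyses F3 to 5.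

Step 5. The peracid must choose the silyl enol ether over the isopropenyl group and the α face over the β face. The fallback sets out from 9 and comes back at 12, hydroxylating a metal enolate with an N‑sulfonyloxaziridine, which does not touch isolated alkenes. MeLi in THF at 0 °C cleaves 9 to the lithium enolate 8, which is treated at −78 °C with 3-phenyl-2-(phenylsulfonyl)oxaziridine (Davis reagent) and quenched with aq NH4Cl to give 12. This detour makes no compound outside the compound list (F0).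

## Further compounds

F1 | step 2 | (3S,5S)-2,3-dimethyl-5-(prop-1-en-2-yl)cyclohexan-1-one (C2 epimers) | C[C@H]1C[C@H](C(C)=C)CC(=O)C1C
F2 | step 2 | N-benzyl imine of F1 | C[C@H]1C[C@H](C(C)=C)CC(=NCc2ccccc2)C1C
F3 | step 2 | N-benzyl imine (at the ring carbonyl) of diketone 5 | CC(=O)CC[C@]1(C)[C@@H](C)C[C@H](C(C)=C)CC1=NCc1ccccc1
F0 | step 5 | none | none
F4 | step 14 | 2α-(tert-butyldiphenylsilyloxy)-7β-(trimethylsilylethynyl)-4β,5β-dimethyl-10αH-decalin-8α,9α-diol | C[Si](C)(C)C#C[C@H]1C[C@]2(C)[C@@H](C)C[C@H](O[Si](c3ccccc3)(c3ccccc3)C(C)(C)C)C[C@H]2[C@H](O)[C@@H]1O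
F5 | step 14 | 2α-(tert-butyldiphenylsilyloxy)-7β-ethynyl-4β,5β-dimethyl-10αH-decalin-8α,9α-diol | C#C[C@H]1C[C@]2(C)[C@@H](C)C[C@H](O[Si](c3ccccc3)(c3ccccc3)C(C)(C)C)C[C@H]2[C@H](O)[C@@H]1O
F6 | step 14 | alkenylalane from methylalumination of F5 (aluminium cis to the new methyl, both hydroxyls as dimethylaluminium alkoxides) | C[Al](C)/C=C(\C)[C@H]1C[C@]2(C)[C@@H](C)C[C@H](O[Si](c3ccccc3)(c3ccccc3)C(C)(C)C)C[C@H]2[C@H](O[Al](C)C)[C@@H]1O[Al](C)C
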